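Labdane numbering is used (C18 = 4α carbon and C19 = 4β carbon on C4, C20 on C10, C17 on C8, side chain C11–C16; β = face of C20). Ring A (C1–C5, C10) is a masked cyclohexene: with a C1=C2 double bond in place, C3–C4 and C5–C10 are the two σ-bonds of a [4+2] adduct, and C5–C10 is also the fusion bond of ring B (C5–C10), so a diene C10=C1–C2=C3 tied through C9–C6 to a dienophile C4=C5 closes both carbocycles in one event.
Retrosynthetic cuts, in order: acetate and silyl ether; O16–C15 (dihydrofuran ring D); C8–C17; O9–C13 (spiro tetrahydrofuran ring C); C9–C11; then C3–C4 together with C5–C10 (rings A and B); the open-chain trienal is cut at C4=C5, C8–C9 and C10=C1.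
Forward: Wittig (C10=C1), enantioselective dialkylzinc addition (C8–C9), Knoevenagel and redox adjustment (C4=C5 enal), intramolecular Diels–Alder reaction (rings A and B), Suzuki coupling of epoxide fragment 27 at C9, ketohydroxylation, epoxide opening (ring C), diosphenol formation and methyl addition at C8, alkynol cycloisomerisation (ring D), acetylation, desilylation.
Stereochemistry: the C9 carbinol (ligand control) steers the π-face of the cycloaddition and is oxidised away afterwards; C4, C5 and C10 follow from the (E)-enal, the endo formyl group and the trans-fused transition state; C13 comes from a Sharpless epoxidation and is transferred with inversion; C9–O and C8–CH3 are introduced from the α-face, anti to the C10 methyl group.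

Key step: step 10

Remark: TBS = tert-butyldimethylsilyl, TBDPS = tert-butyldiphenylsilyl; "heptanorlabdane" means 11,12,13,14,15,16,17-heptanorlabdane (5α-H, 10β-CH3); the C9 silyl ether is assumed to take the inside (pseudo-axial) position in step 10, and since C9 is oxidised in step 13 the enantiomeric carbinol would be carried through if the other face proved to be preferred.

Step 1
Reactants: 1 acrolein; 2 2-(triphenylphosphoranylidene)propanal
Product: 3 (2E)-2-methylpenta-2,4-dienal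
Conditions: CH2Cl2, 0 °C to rt
Reagents that add atoms: none
Why: Wittig olefination with the formyl-stabilised ylide should give the (E)-2-methyl enal (CHO trans to the vinyl group), which fixes the later C10=C1 geometry.

Step 2
Reactants: 4 2-(3-chloropropyl)-1,3-dioxolane
Product: 5 2-(3-iodopropyl)-1,3-dioxolane
Conditions: NaI, NaHCO3 (cat.), acetone, reflux
Reagents that add atoms: sodium iodide (NaI), [Na+].[I-]
Why: Finkelstein exchange driven by precipitation of NaCl should give the iodide needed for iodine–zinc exchange.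

Step 3
Reactants: 5 2-(3-iodopropyl)-1,3-dioxolane; 3 (2E)-2-methylpenta-2,4-dienal
Product: 7 (4R,5E)-1-(1,3-dioxolan-2-yl)-5-methylocta-5,7-dien-4-ol, via dialkylzinc 6 (not isolated)
Conditions: 5 (2.5 equiv), Et2Zn, CuI (cat.), 50 °C, volatiles removed; then (1S,2S)-N,N'-bis(trifluoromethylsulfonyl)cyclohexane-1,2-diamine (8 mol%), Ti(OiPr)4, toluene, −20 °C, 3
Reagents that add atoms: none
Why: Iodine–zinc exchange followed by the titanium bis(sulfonamide)-catalysed enantioselective 1,2-addition of a functionalised dialkylzinc to an α-methyl enal should set C9 as R by ligand-controlled Re-face alkyl transfer.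

Step 4
Reactants: 7 (4R,5E)-1-(1,3-dioxolan-2-yl)-5-methylocta-5,7-dien-4-ol
Product: 8 2-[(4R,5E)-4-(TBS-oxy)-5-methylocta-5,7-dien-1-yl]-1,3-dioxolane
Conditions: t-BuMe2SiCl, imidazole, DMF, rt
Reagents that add atoms: tert-butyl(chloro)dimethylsilane, C[Si](C)(Cl)C(C)(C)C
Why: Standard imidazole-promoted silylation protects the dienylic carbinol, whose ether oxygen later serves as the stereocontrol element.

Step 5
Reactants: 8 2-[(4R,5E)-4-(TBS-oxy)-5-methylocta-5,7-dien-1-yl]-1,3-dioxolane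
Product: 9 (5R,6E)-5-(TBS-oxy)-6-methylnona-6,8-dienal
Conditions: PPTS (0.2 equiv), acetone/H2O 9:1, 55 °C
Reagents that add atoms: water, O
Why: Mild acid-catalysed acetal hydrolysis should free the C5 aldehyde while the secondary TBS ether survives.

Step 6
Reactants: 9 (5R,6E)-5-(TBS-oxy)-6-methylnona-6,8-dienal; 10 dimethyl malonate
Product: 11 dimethyl 2-[(5R,6E)-5-(TBS-oxy)-6-methylnona-6,8-dien-1-ylidene]propanedioate
Conditions: piperidine (10 mol%), AcOH (10 mol%), 4 Å molecular sieves, CH2Cl2, 0 °C to rt, used at once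
Reagents that add atoms: none
Why: Knoevenagel condensation forms C4=C5 with both C18 and C19 in place and without any alkene-geometry issue.

Step 7
Reactants: 11 dimethyl 2-[(5R,6E)-5-(TBS-oxy)-6-methylnona-6,8-dien-1-ylidene]propanedioate
Product: 12 2-[(5R,6E)-5-(TBS-oxy)-6-methylnona-6,8-dien-1-ylidene]propane-1,3-diol
Conditions: i-Bu2AlH (4.5 equiv), CH2Cl2, −78 to −40 °C; aqueous sodium potassium tartrate
Reagents that add atoms: none
Why: 1,2-Reduction of both conjugated esters by i-Bu2AlH at low temperature should give the 2-alkylidene-1,3-diol.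

Step 8
Reactants: 12 2-[(5R,6E)-5-(TBS-oxy)-6-methylnona-6,8-dien-1-ylidene]propane-1,3-diol
Product: 13 (2E,7R,8E)-2-(TBDPS-oxymethyl)-7-(TBS-oxy)-8-methylundeca-2,8,10-trien-1-ol (free CH2OH cis to the chain)
Conditions: NaH (1.0 equiv), THF, 0 °C; t-BuPh2SiCl (1.0 equiv)
Reagents that add atoms: tert-butyl(chloro)diphenylsilane, CC(C)(C)[Si](Cl)(c1ccccc1)c1ccccc1
Why: Monosilylation of the diol through its monoalkoxide should occur mainly at the less hindered hydroxymethyl group, and the regioisomeric monoether leads to the same enal 15 after step 9.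

Step 9
Reactants: 13 (2E,7R,8E)-2-(TBDPS-oxymethyl)-7-(TBS-oxy)-8-methylundeca-2,8,10-trien-1-ol
Product: 15 (2E,7R,8E)-2-(TBDPS-oxymethyl)-7-(TBS-oxy)-8-methylundeca-2,8,10-trienal, via (Z)-enal 14 (not isolated)
Conditions: MnO2, CH2Cl2, rt; then PhSH (5 mol%), Et3N (5 mol%), rt
Reagents that add atoms: none
Why: Allylic oxidation with MnO2 gives the enal, and reversible thia-Michael addition should equilibrate it to the thermodynamically preferred (E)-isomer with CHO trans and CH2OTBDPS cis to the chain.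

Step 10
Reactants: 15 (2E,7R,8E)-2-(TBDPS-oxymethyl)-7-(TBS-oxy)-8-methylundeca-2,8,10-trienal
Product: 16 9α-(TBS-oxy)-19-(TBDPS-oxy)-heptanorlabd-1-en-18-al
Conditions: Me2AlCl (0.3 equiv), CH2Cl2, −78 to −20 °C
Reagents that add atoms: none
Why: Coordination of Me2AlCl to the enal lowers its LUMO, and the triene should undergo a concerted but asynchronous suprafacial [4+2] cycloaddition in which C5–C10 forms ahead of C3–C4. The closest known reaction type is the alkylaluminium chloride promoted intramolecular Diels–Alder reaction of (E)-2-substituted undeca-2,8,10-trienals, which gives trans-fused octalins with the formyl group endo. Ring A is closed as the new cyclohexene by both bonds of the cycloaddition, and ring B is closed by the C5–C10 bond alone through a chair-like arrangement of the four-carbon tether C6–C9 (fused, type 1 mode, tether exo). C5 (α-H) and C10 (β-CH3) come from this anti transition state, C4 (CHO α, CH2OTBDPS β) from the (E)-enal geometry together with the endo formyl group, and the absolute sense from the C9 silyloxy stereocentre, which takes the inside position eclipsing C10=C1 so that the dienophile adds anti to the C9–H bond. The step needs trans over cis fusion and one π-face: the first is secured by the endo preference of the complexed aldehyde, which is trans to the tether, the second by the allylic silyl ether, and the low temperature avoids the [1,5]-hydrogen shift open to the (Z)-methyl diene.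

Step 11
Reactants: 16 9α-(TBS-oxy)-19-(TBDPS-oxy)-heptanorlabd-1-en-18-al
Product: 17 18,18-(ethane-1,2-diyldisulfanediyl)-9α-(TBS-oxy)-19-(TBDPS-oxy)-heptanorlabd-1-ene
Conditions: HS(CH2)2SH, BF3·OEt2 (0.3 equiv), CH2Cl2, −20 °C
Reagents that add atoms: ethane-1,2-dithiol, SCCS
Why: Lewis-acid catalysed dithioacetalisation of the neopentyl aldehyde at low temperature should leave both silyl ethers intact.

Step 12
Reactants: 17 18,18-(ethane-1,2-diyldisulfanediyl)-9α-(TBS-oxy)-19-(TBDPS-oxy)-heptanorlabd-1-ene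
Product: 18 9α-(TBS-oxy)-19-(TBDPS-oxy)-heptanorlabdane
Conditions: Raney Ni (W-2), H2 (1 atm), EtOH, reflux
Reagents that add atoms: none
Why: Mozingo desulfurisation turns C18 into the 4α-methyl group, and the same catalyst under hydrogen should saturate the cis-disubstituted C1=C2 bond without touching a stereocentre.

Step 13
Reactants: 18 9α-(TBS-oxy)-19-(TBDPS-oxy)-heptanorlabdane
Product: 20 19-(TBDPS-oxy)-heptanorlabdan-9-one, via carbinol 19 (not isolated)
Conditions: CrO3, H2SO4, H2O, acetone, 0 °C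
Reagents that add atoms: none
Why: Jones oxidation should hydrolyse the more acid-labile secondary TBS ether and oxidise the freed carbinol in the same flask, removing the C9 control element while the far more acid-stable primary TBDPS ether stays.

Step 14
Reactants: 20 19-(TBDPS-oxy)-heptanorlabdan-9-one
Product: 21 19-(TBDPS-oxy)-heptanorlabd-8-en-9-yl trifluoromethanesulfonate
Conditions: KN(SiMe3)2, THF, −78 °C; PhNTf2, −78 to 0 °C
Reagents that add atoms: N-phenylbis(trifluoromethanesulfonimide), O=S(=O)(N(c1ccccc1)S(=O)(=O)C(F)(F)F)C(F)(F)F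
Why: Enolisation is only possible toward C8 because C10 is quaternary, so O-triflation of the potassium enolate should give the 8(9)-enol triflate as a single regioisomer.

Step 15
Reactants: 22 2-bromoprop-2-en-1-ol; 23 ethynyl(trimethyl)silane
Product: 24 2-methylidene-4-(trimethylsilyl)but-3-yn-1-ol
Conditions: Pd(PPh3)2Cl2 (2 mol%), CuI (4 mol%), i-Pr2NH, THF, rt
Reagents that add atoms: none
Why: Sonogashira coupling of the vinyl bromide with the terminal alkyne assembles C12, C13, C14, C15 and C16 of the side chain.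

Step 16
Reactants: 24 2-methylidene-4-(trimethylsilyl)but-3-yn-1-ol
Product: 25 [(2S)-2-[(trimethylsilyl)ethynyl]oxiran-2-yl]methanol
Conditions: Ti(OiPr)4 (20 mol%), L-(+)-diisopropyl tartrate (24 mol%), t-BuOOH, 4 Å molecular sieves, CH2Cl2, −20 °C
Reagents that add atoms: tert-butyl hydroperoxide, CC(C)(C)OO
Why: Sharpless asymmetric epoxidation of the 2-substituted allylic alcohol with the L-(+)-tartrate should deliver oxygen to the face that gives the (S)-epoxy alcohol and so sets C13.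

Step 17
Reactants: 25 [(2S)-2-[(trimethylsilyl)ethynyl]oxiran-2-yl]methanol
Product: 26 (2R)-2-[(trimethylsilyl)ethynyl]oxirane-2-carbaldehyde
Conditions: Dess–Martin periodinane, NaHCO3, CH2Cl2, 0 °C
Reagents that add atoms: none
Why: Buffered Dess–Martin oxidation gives the epoxy aldehyde, whose quaternary α-carbon cannot epimerise (the descriptor changes only by priority).

Step 18
Reactants: 26 (2R)-2-[(trimethylsilyl)ethynyl]oxirane-2-carbaldehyde
Product: 27 (2R)-2-ethenyl-2-[(trimethylsilyl)ethynyl]oxirane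
Conditions: Ph3PCH3Br, KN(SiMe3)2, THF, −78 to 0 °C
Reagents that add atoms: methyltriphenylphosphonium bromide, C[P+](c1ccccc1)(c1ccccc1)c1ccccc1.[Br-]
Why: Wittig methylenation adds C11 and gives the vinyl group needed for hydroboration.

Step 19
Reactants: 27 (2R)-2-ethenyl-2-[(trimethylsilyl)ethynyl]oxirane; 21 19-(TBDPS-oxy)-heptanorlabd-8-en-9-yl trifluoromethanesulfonate
Product: 29 (13R)-19-(TBDPS-oxy)-13,16-epoxy-15-(trimethylsilyl)-17-norlabd-8-en-14-yne, via alkylborane 28 (not isolated)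
Conditions: 27, 9-BBN, THF, 0 °C to rt; then 21, Pd(dppf)Cl2 (5 mol%), AsPh3, Cs2CO3, DMF/H2O, rt
Reagents that add atoms: none
Why: Anti-Markovnikov hydroboration of the vinyl group (much faster than that of the silylalkyne) followed by B-alkyl Suzuki–Miyaura coupling with the enol triflate should form C9–C11 and leave the 8(9)-alkene in place.

Step 20
Reactants: 29 (13R)-19-(TBDPS-oxy)-13,16-epoxy-15-(trimethylsilyl)-17-norlabd-8-en-14-yne
Product: 30 (13R)-19-(TBDPS-oxy)-13,16-epoxy-9α-hydroxy-15-(trimethylsilyl)-17-norlabd-14-yn-8-one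
Conditions: RuCl3 (2 mol%), KHSO5 (as 2KHSO5·KHSO4·K2SO4), NaHCO3, EtOAc/MeCN/H2O, rt, 10 min
Reagents that add atoms: potassium peroxymonosulfate (KHSO5), [K+].[O-]S(=O)(=O)OO
Why: RuO4-catalysed ketohydroxylation should add to the electron-rich trisubstituted alkene from the α-face, anti to the C10 methyl group, giving the 9α-tertiary alcohol and the C8 ketone directly.

Step 21
Reactants: 30 (13R)-19-(TBDPS-oxy)-13,16-epoxy-9α-hydroxy-15-(trimethylsilyl)-17-norlabd-14-yn-8-one
Product: 31 (13S)-19-(TBDPS-oxy)-9α,13-epoxy-16-hydroxy-15-(trimethylsilyl)-17-norlabd-14-yn-8-one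
Conditions: camphorsulfonic acid (10 mol%), CH2Cl2, 0 °C
Reagents that add atoms: none
Why: Acid-catalysed 5-exo epoxide opening by the 9α-hydroxyl at the fully substituted propargylic carbon C13 should proceed with inversion, closing ring C, setting C13 as S and freeing the C16 hydroxyl.

Step 22
Reactants: 31 (13S)-19-(TBDPS-oxy)-9α,13-epoxy-16-hydroxy-15-(trimethylsilyl)-17-norlabd-14-yn-8-one
Product: 32 (13S)-19-(TBDPS-oxy)-9α,13-epoxy-7,16-dihydroxy-17-norlabd-6-en-14-yn-8-one
Conditions: KOtBu, O2 (1 atm), THF/t-BuOH, 0 °C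
Reagents that add atoms: dioxygen, O=O
Why: Base-mediated autoxidation at C7, the only enolisable position of the ketone, should give the 7,8-dione as its diosphenol (enol toward C6), and the alkoxide medium also cleaves the alkynyl–silicon bond.

Step 23
Reactants: 32 (13S)-19-(TBDPS-oxy)-9α,13-epoxy-7,16-dihydroxy-17-norlabd-6-en-14-yn-8-one
Product: 33 (13S)-19-(TBDPS-oxy)-9α,13-epoxy-8β,16-dihydroxylabd-14-yn-7-one
Conditions: MeMgBr (6 equiv), THF, −20 to 0 °C; aqueous NH4Cl
Reagents that add atoms: methylmagnesium bromide (MeMgBr), C[Mg]Br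
Why: Grignard 1,2-addition to the C8 carbonyl of the enolised 1,2-dione should occur from the α-face (equatorial attack, anti to the syn-axial C10 methyl group) to give 8α-CH3 and 8β-OH, and the C7 enolate becomes the ketone on work-up.

Step 24
Reactants: 33 (13S)-19-(TBDPS-oxy)-9α,13-epoxy-8β,16-dihydroxylabd-14-yn-7-one
Product: 34 (13S)-19-(TBDPS-oxy)-9α,13:15,16-diepoxy-8β-hydroxylabd-14-en-7-one
Conditions: Mo(CO)6 (25 mol%), Et3N, Et2O, hν (350 nm), rt
Reagents that add atoms: none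
Why: Molybdenum pentacarbonyl-catalysed cycloisomerisation of the 3-butyn-1-ol unit through a metal vinylidene should close ring D by 5-endo attack of O16 on C15 under basic conditions that the acid-labile allylic ether tolerates.

Step 25
Reactants: 34 (13S)-19-(TBDPS-oxy)-9α,13:15,16-diepoxy-8β-hydroxylabd-14-en-7-one
Product: 35 (13S)-8β-acetoxy-19-(TBDPS-oxy)-9α,13:15,16-diepoxylabd-14-en-7-one
Conditions: Ac2O, DMAP, Et3N, CH2Cl2, 40 °C
Reagents that add atoms: acetic anhydride, CC(=O)OC(C)=O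
Why: DMAP-catalysed acylation should acetylate the only free hydroxyl, the tertiary 8β-alcohol, under base that the enol ether tolerates.

Step 26
Reactants: 35 (13S)-8β-acetoxy-19-(TBDPS-oxy)-9α,13:15,16-diepoxylabd-14-en-7-one
Product: 36 (13S)-8β-acetoxy-9α,13:15,16-diepoxy-19-hydroxylabd-14-en-7-one (target)
Conditions: Bu4NF, AcOH (1:1), THF, 0 °C to rt
Reagents that add atoms: none
Why: Buffered fluoride desilylation should free the C19 alcohol without touching the tertiary acetate or the dihydrofuran.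

Compound list
1 | acrolein | C=CC=O | starting material
2 | 2-(triphenylphosphoranylidene)propanal | CC(C=O)=P(c1ccccc1)(c1ccccc1)c1ccccc1 | starting material
3 | (2E)-2-methylpenta-2,4-dienal | O=C/C(C)=C/C=C | intermediate
4 | 2-(3-chloropropyl)-1,3-dioxolane | ClCCCC1OCCO1 | starting material
5 | 2-(3-iodopropyl)-1,3-dioxolane | ICCCC1OCCO1 | intermediate
6 | bis[3-(1,3-dioxolan-2-yl)propyl]zinc | C1COC(CCC[Zn]CCCC2OCCO2)O1 | intermediate
7 | (4R,5E)-1-(1,3-dioxolan-2-yl)-5-methylocta-5,7-dien-4-ol | C1COC(CCC[C@@H](O)/C(C)=C/C=C)O1 | intermediate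
8 | 2-[(4R,5E)-4-(TBS-oxy)-5-methylocta-5,7-dien-1-yl]-1,3-dioxolane | C1COC(CCC[C@@H](O[Si](C)(C)C(C)(C)C)/C(C)=C/C=C)O1 | intermediate
9 | (5R,6E)-5-(TBS-oxy)-6-methylnona-6,8-dienal | O=CCCC[C@@H](O[Si](C)(C)C(C)(C)C)/C(C)=C/C=C | intermediate
10 | dimethyl malonate | COC(=O)CC(=O)OC | starting material
11 | dimethyl 2-[(5R,6E)-5-(TBS-oxy)-6-methylnona-6,8-dien-1-ylidene]propanedioate | COC(=O)C(C(=O)OC)=CCCC[C@@H](O[Si](C)(C)C(C)(C)C)/C(C)=C/C=C | intermediate
12 | 2-[(5R,6E)-5-(TBS-oxy)-6-methylnona-6,8-dien-1-ylidene]propane-1,3-diol | OCC(CO)=CCCC[C@@H](O[Si](C)(C)C(C)(C)C)/C(C)=C/C=C | intermediate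
13 | (2E,7R,8E)-2-(TBDPS-oxymethyl)-7-(TBS-oxy)-8-methylundeca-2,8,10-trien-1-ol | OC/C(CO[Si](c1ccccc1)(c1ccccc1)C(C)(C)C)=C\CCC[C@@H](O[Si](C)(C)C(C)(C)C)/C(C)=C/C=C | intermediate
14 | (2Z,7R,8E)-2-(TBDPS-oxymethyl)-7-(TBS-oxy)-8-methylundeca-2,8,10-trienal | O=C/C(CO[Si](c1ccccc1)(c1ccccc1)C(C)(C)C)=C\CCC[C@@H](O[Si](C)(C)C(C)(C)C)/C(C)=C/C=C | intermediate
15 | (2E,7R,8E)-2-(TBDPS-oxymethyl)-7-(TBS-oxy)-8-methylundeca-2,8,10-trienal | O=C/C(CO[Si](c1ccccc1)(c1ccccc1)C(C)(C)C)=C/CCC[C@@H](O[Si](C)(C)C(C)(C)C)/C(C)=C/C=C | intermediate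
16 | 9α-(TBS-oxy)-19-(TBDPS-oxy)-heptanorlabd-1-en-18-al | C1CC[C@H]2[C@@](C=O)(CO[Si](c3ccccc3)(c3ccccc3)C(C)(C)C)CC=C[C@]2(C)[C@@H]1O[Si](C)(C)C(C)(C)C | intermediate
17 | 18,18-(ethane-1,2-diyldisulfanediyl)-9α-(TBS-oxy)-19-(TBDPS-oxy)-heptanorlabd-1-ene | C1CC[C@H]2[C@@](C3SCCS3)(CO[Si](c3ccccc3)(c3ccccc3)C(C)(C)C)CC=C[C@]2(C)[C@@H]1O[Si](C)(C)C(C)(C)C | intermediate
18 | 9α-(TBS-oxy)-19-(TBDPS-oxy)-heptanorlabdane | C1CC[C@H]2[C@@](C)(CO[Si](c3ccccc3)(c3ccccc3)C(C)(C)C)CCC[C@]2(C)[C@@H]1O[Si](C)(C)C(C)(C)C | intermediate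
19 | 19-(TBDPS-oxy)-heptanorlabdan-9α-ol | C1CC[C@H]2[C@@](C)(CO[Si](c3ccccc3)(c3ccccc3)C(C)(C)C)CCC[C@]2(C)[C@@H]1O | intermediate
20 | 19-(TBDPS-oxy)-heptanorlabdan-9-one | C1CC[C@H]2[C@@](C)(CO[Si](c3ccccc3)(c3ccccc3)C(C)(C)C)CCC[C@]2(C)C1=O | intermediate
21 | 19-(TBDPS-oxy)-heptanorlabd-8-en-9-yl trifluoromethanesulfonate | C1C[C@H]2[C@@](C)(CO[Si](c3ccccc3)(c3ccccc3)C(C)(C)C)CCC[C@]2(C)C(OS(=O)(=O)C(F)(F)F)=C1 | intermediate
22 | 2-bromoprop-2-en-1-ol | OCC(Br)=C | starting material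
23 | ethynyl(trimethyl)silane | C#C[Si](C)(C)C | starting material
24 | 2-methylidene-4-(trimethylsilyl)but-3-yn-1-ol | OCC(=C)C#C[Si](C)(C)C | intermediate
25 | [(2S)-2-[(trimethylsilyl)ethynyl]oxiran-2-yl]methanol | OC[C@@]1(C#C[Si](C)(C)C)CO1 | intermediate
26 | (2R)-2-[(trimethylsilyl)ethynyl]oxirane-2-carbaldehyde | O=C[C@@]1(C#C[Si](C)(C)C)CO1 | intermediate
27 | (2R)-2-ethenyl-2-[(trimethylsilyl)ethynyl]oxirane | C=C[C@@]1(C#C[Si](C)(C)C)CO1 | intermediate
28 | 9-[2-[(2R)-2-[(trimethylsilyl)ethynyl]oxiran-2-yl]ethyl]-9-borabicyclo[3.3.1]nonane | B1(CC[C@@]2(C#C[Si](C)(C)C)CO2)C3CCCC1CCC3 | intermediate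
29 | (13R)-19-(TBDPS-oxy)-13,16-epoxy-15-(trimethylsilyl)-17-norlabd-8-en-14-yne | C1C[C@H]2[C@@](C)(CO[Si](c3ccccc3)(c3ccccc3)C(C)(C)C)CCC[C@]2(C)C(CC[C@@]3(C#C[Si](C)(C)C)CO3)=C1 | intermediate
30 | (13R)-19-(TBDPS-oxy)-13,16-epoxy-9α-hydroxy-15-(trimethylsilyl)-17-norlabd-14-yn-8-one | O=C1CC[C@H]2[C@@](C)(CO[Si](c3ccccc3)(c3ccccc3)C(C)(C)C)CCC[C@]2(C)[C@@]1(O)CC[C@@]1(C#C[Si](C)(C)C)CO1 | intermediate
31 | (13S)-19-(TBDPS-oxy)-9α,13-epoxy-16-hydroxy-15-(trimethylsilyl)-17-norlabd-14-yn-8-one | O=C1CC[C@H]2[C@@](C)(CO[Si](c3ccccc3)(c3ccccc3)C(C)(C)C)CCC[C@]2(C)[C@@]12CC[C@@](CO)(C#C[Si](C)(C)C)O2 | intermediate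
32 | (13S)-19-(TBDPS-oxy)-9α,13-epoxy-7,16-dihydroxy-17-norlabd-6-en-14-yn-8-one | O=C1C(O)=C[C@H]2[C@@](C)(CO[Si](c3ccccc3)(c3ccccc3)C(C)(C)C)CCC[C@]2(C)[C@@]12CC[C@@](CO)(C#C)O2 | intermediate
33 | (13S)-19-(TBDPS-oxy)-9α,13-epoxy-8β,16-dihydroxylabd-14-yn-7-one | O[C@@]1(C)C(=O)C[C@H]2[C@@](C)(CO[Si](c3ccccc3)(c3ccccc3)C(C)(C)C)CCC[C@]2(C)[C@@]12CC[C@@](CO)(C#C)O2 | intermediate
34 | (13S)-19-(TBDPS-oxy)-9α,13:15,16-diepoxy-8β-hydroxylabd-14-en-7-one | O[C@@]1(C)C(=O)C[C@H]2[C@@](C)(CO[Si](c3ccccc3)(c3ccccc3)C(C)(C)C)CCC[C@]2(C)[C@@]12CC[C@@]1(C=COC1)O2 | intermediate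
35 | (13S)-8β-acetoxy-19-(TBDPS-oxy)-9α,13:15,16-diepoxylabd-14-en-7-one | CC(=O)O[C@@]1(C)C(=O)C[C@H]2[C@@](C)(CO[Si](c3ccccc3)(c3ccccc3)C(C)(C)C)CCC[C@]2(C)[C@@]12CC[C@@]1(C=COC1)O2 | intermediate
36 | (13S)-8β-acetoxy-9α,13:15,16-diepoxy-19-hydroxylabd-14-en-7-one | CC(=O)O[C@@]1(C)C(=O)C[C@H]2[C@@](C)(CO)CCC[C@]2(C)[C@@]12CC[C@@]1(C=COC1)O2 | target

Total step count: 26 (22 in the main line, including the halide exchange of step 2, and 4 for fragment 27).
Longest linear sequence: 21 steps (steps 1, 3 to 14 and 19 to 26).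

Steps most likely to fail

Step 10. The cycloaddition may be too slow at the doubly substituted diene terminus, whose (Z)-methyl group disfavours the s-cis conformer, so that forcing leads to a [1,5]-hydrogen shift or to polymerisation. The fallback sets out from 11 and comes back at 18. The doubly activated alkylidene malonate 11 is cyclised instead (ZnBr2, CH2Cl2, rt, or toluene, 80 °C) to dimethyl 9α-(TBS-oxy)-heptanorlabd-1-ene-18,19-dioate F1. LiAlH4 reduces it to 9α-(TBS-oxy)-heptanorlabd-1-ene-18,19-diol F2. TsCl in pyridine at 0 °C should sulfonylate the less hindered equatorial 4α-hydroxymethyl group to give 19-hydroxy-9α-(TBS-oxy)-heptanorlabd-1-en-18-yl 4-methylbenzenesulfonate F3. t-BuPh2SiCl with imidazole and DMAP protects the axial hydroxymethyl group as 19-(TBDPS-oxy)-9α-(TBS-oxy)-heptanorlabd-1-en-18-yl 4-methylbenzenesulfonate F4. LiEt3BH in refluxing THF reduces the neopentyl sulfonate to 19-(TBDPS-oxy)-9α-(TBS-oxy)-heptanorlabd-1-ene F5, and hydrogenation (H2, Pd/C, EtOAc) gives 18.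

Step 20. Over-oxidation with cleavage of the C8–C9 bond, or competing oxidation of the silylalkyne by RuO4, may erode the ketol. The fallback sets out from 29 and comes back at 30. Dihydroxylation with OsO4 (cat.) and N-methylmorpholine N-oxide from the α-face gives (13R)-19-(TBDPS-oxy)-13,16-epoxy-15-(trimethylsilyl)-17-norlabd-14-yne-8α,9α-diol F6, and its secondary hydroxyl is oxidised with SO3·pyridine, DMSO and i-Pr2NEt to 30.

Step 23. The Grignard reagent first deprotonates the diosphenol, and addition to the resulting enolate may stall or lose facial selectivity. The fallback sets out from 32 and comes back at 33. The diosphenol is silylated (Me3SiCl, Et3N, THF) to (13S)-19-(TBDPS-oxy)-9α,13-epoxy-7,16-bis(trimethylsilyloxy)-17-norlabd-6-en-14-yn-8-one F7. MeLi with CeCl3 at −78 °C then adds to the now neutral C8 ketone from the α-face to give (13S)-19-(TBDPS-oxy)-9α,13-epoxy-7,16-bis(trimethylsilyloxy)labd-6-en-14-yn-8β-ol F8, and aqueous citric acid hydrolyses the silyl enol ether and the primary silyl ether to 33.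

Further compounds
F1 | step 10 | dimethyl 9α-(TBS-oxy)-heptanorlabd-1-ene-18,19-dioate | C1CC[C@H]2C(C(=O)OC)(C(=O)OC)CC=C[C@]2(C)[C@@H]1O[Si](C)(C)C(C)(C)C
F2 | step 10 | 9α-(TBS-oxy)-heptanorlabd-1-ene-18,19-diol | C1CC[C@H]2C(CO)(CO)CC=C[C@]2(C)[C@@H]1O[Si](C)(C)C(C)(C)C
F3 | step 10 | 19-hydroxy-9α-(TBS-oxy)-heptanorlabd-1-en-18-yl 4-methylbenzenesulfonate | C1CC[C@H]2[C@@](COS(=O)(=O)c3ccc(C)cc3)(CO)CC=C[C@]2(C)[C@@H]1O[Si](C)(C)C(C)(C)C
F4 | step 10 | 19-(TBDPS-oxy)-9α-(TBS-oxy)-heptanorlabd-1-en-18-yl 4-methylbenzenesulfonate | C1CC[C@H]2[C@@](COS(=O)(=O)c3ccc(C)cc3)(CO[Si](c3ccccc3)(c3ccccc3)C(C)(C)C)CC=C[C@]2(C)[C@@H]1O[Si](C)(C)C(C)(C)C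
F5 | step 10 | 19-(TBDPS-oxy)-9α-(TBS-oxy)-heptanorlabd-1-ene | C1CC[C@H]2[C@@](C)(CO[Si](c3ccccc3)(c3ccccc3)C(C)(C)C)CC=C[C@]2(C)[C@@H]1O[Si](C)(C)C(C)(C)C
F6 | step 20 | (13R)-19-(TBDPS-oxy)-13,16-epoxy-15-(trimethylsilyl)-17-norlabd-14-yne-8α,9α-diol | O[C@@H]1CC[C@H]2[C@@](C)(CO[Si](c3ccccc3)(c3ccccc3)C(C)(C)C)CCC[C@]2(C)[C@@]1(O)CC[C@@]1(C#C[Si](C)(C)C)CO1
F7 | step 23 | (13S)-19-(TBDPS-oxy)-9α,13-epoxy-7,16-bis(trimethylsilyloxy)-17-norlabd-6-en-14-yn-8-one | O=C1C(O[Si](C)(C)C)=C[C@H]2[C@@](C)(CO[Si](c3ccccc3)(c3ccccc3)C(C)(C)C)CCC[C@]2(C)[C@@]12CC[C@@](CO[Si](C)(C)C)(C#C)O2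
F8 | step 23 | (13S)-19-(TBDPS-oxy)-9α,13-epoxy-7,16-bis(trimethylsilyloxy)labd-6-en-14-yn-8β-ol | O[C@@]1(C)C(O[Si](C)(C)C)=C[C@H]2[C@@](C)(CO[Si](c3ccccc3)(c3ccccc3)C(C)(C)C)CCC[C@]2(C)[C@@]12CC[C@@](CO[Si](C)(C)C)(C#C)O2
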